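**Retrosynthetic overview**

1. Late adjustments (aryl bromide → phenol, chromane → 2H-chromene, formyl → methyl) lead back to a cyclohexenecarbaldehyde that carries a 5-bromochromane.
2. Key disconnection: retro-[4+2] of the cyclohexene across C1–C2 and C5–C6, giving (E)-3-methylpenta-1,3-diene and a 2-alkylacrolein. The enabling feature is that the ring's only double bond, C3=C4, lies between C2 and C5 opposite the C1–C6 edge, and that quaternary C1 carries a methyl (carried as formyl) cis to the C2 methyl, the pattern of an endo adduct of an (E)-diene.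
3. The 2-alkylacrolein comes from a chromane propanal by one-carbon homologation and α-methylenation; the propanal comes from oxidative cleavage of a prenyl side chain.
4. Chiral pool: (R)-linalool supplies chromene C2 with its methyl and oxygen (linalool C3), pyran C3/C4 (the vinyl group), the ethylene tether (C4, C5) and the future quaternary cyclohexene carbon (C6). The arene is the symmetric 1,3-dibromo-2-iodo-4,5,6-trimethoxybenzene.
5. Ring order: pyran ring first (B-alkyl Suzuki coupling, then Pd-catalysed C–O closure), cyclohexene second (Diels–Alder), pyran unsaturation and phenol last.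

Key step: step 8

Remark: (R)-(−)-linalool of high enantiomeric purity is assumed as purchased; the R/S label at the chromane carbon changes in 6 and 9 only because CIP priorities of the side chains change, the spatial arrangement of linalool is kept throughout; diene 13 may contain its (Z)-isomer, which should not react.

**Route**

Step 1
Reactants: 1 1,2,3-trimethoxybenzene
Product: 2 1,5-dibromo-2,3,4-trimethoxybenzene
Conditions: NBS (2.1 equiv), MeCN, 0 °C to rt
Reagents that add atoms: N-bromosuccinimide, O=C1CCC(=O)N1Br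
Why: Electrophilic aromatic bromination, in which C4 and then C6 (each ortho to one and para to another methoxy group) should react in turn to give the symmetric dibromide, C5 being the least activated site.

Step 2
Reactants: 2 1,5-dibromo-2,3,4-trimethoxybenzene
Product: 4 1,3-dibromo-2-iodo-4,5,6-trimethoxybenzene, via aryllithium 3 (not isolated)
Conditions: LiN(iPr)2 (1.1 equiv), THF, −78 °C; then I2, −78 °C to rt
Reagents that add atoms: iodine, II
Why: Deprotonative lithiation of the only ring C–H, acidified by its two flanking bromines, followed by iodinolysis; holding −78 °C should prevent loss of LiBr to an aryne.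

Step 3
Reactants: 5 (R)-(−)-linalool [(3R)-3,7-dimethylocta-1,6-dien-3-ol]; 4 1,3-dibromo-2-iodo-4,5,6-trimethoxybenzene
Product: 7 (3R)-1-(2,6-dibromo-3,4,5-trimethoxyphenyl)-3,7-dimethyloct-6-en-3-ol, via alkylborane 6 (not isolated)
Conditions: 9-BBN (1.5 equiv), THF, 0 °C to rt; then 4, PdCl2(dppf) (5 mol%), 3 M aq NaOH, THF, 60 °C
Reagents that add atoms: none
Why: Hydroboration/B-alkyl Suzuki–Miyaura coupling, in which 9-BBN should add anti-Markovnikov to the monosubstituted vinyl group only and oxidative addition should occur at C–I in preference to the two C–Br bonds, while the carbinol stereocenter takes no part.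

Step 4
Reactants: 7 (3R)-1-(2,6-dibromo-3,4,5-trimethoxyphenyl)-3,7-dimethyloct-6-en-3-ol
Product: 8 (2R)-5-bromo-6,7,8-trimethoxy-2-methyl-2-(4-methylpent-3-en-1-yl)-3,4-dihydro-2H-chromene
Conditions: Pd(OAc)2 (5 mol%), 2-(di-tert-butylphosphino)-1,1'-binaphthyl (6 mol%), Cs2CO3 (1.5 equiv), toluene, 80 °C
Reagents that add atoms: none
Why: Buchwald–Hartwig-type intramolecular C–O coupling of the tertiary alcohol with an aryl bromide closes the six-membered pyran ring; the two bromines are equivalent by symmetry and the C–O bond at the stereocenter is never broken, so its configuration is retained.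

Step 5
Reactants: 8 (2R)-5-bromo-6,7,8-trimethoxy-2-methyl-2-(4-methylpent-3-en-1-yl)-3,4-dihydro-2H-chromene
Product: 9 3-[(2S)-5-bromo-6,7,8-trimethoxy-2-methyl-3,4-dihydro-2H-chromen-2-yl]propanal
Conditions: OsO4 (2 mol%), NaIO4 (4 equiv), 2,6-lutidine, dioxane/H2O (3:1), rt
Reagents that add atoms: sodium periodate, [Na+].[O-]I(=O)(=O)=O (oxygen passed on by catalytic osmium tetroxide, O=[Os](=O)(=O)=O)
Why: Lemieux–Johnson dihydroxylation and glycol cleavage of the only C=C bond, under conditions to which the aryl bromide and the ethers should be inert.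

Step 6
Reactants: 9 3-[(2S)-5-bromo-6,7,8-trimethoxy-2-methyl-3,4-dihydro-2H-chromen-2-yl]propanal
Product: 11 4-[(2R)-5-bromo-6,7,8-trimethoxy-2-methyl-3,4-dihydro-2H-chromen-2-yl]butanal, via enol ether 10 (not isolated)
Conditions: Ph3P(CH2OMe)Cl, KOtBu, THF, 0 °C; then 2 M aq HCl, THF, rt
Reagents that add atoms: (methoxymethyl)triphenylphosphonium chloride, [Cl-].COC[P+](c1ccccc1)(c1ccccc1)c1ccccc1; water, O
Why: Wittig methoxymethylenation followed by acid hydrolysis of the enol ether, the standard one-carbon homologation of an aldehyde, which the aryl alkyl ether and the aryl bromide should survive.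

Step 7
Reactants: 11 4-[(2R)-5-bromo-6,7,8-trimethoxy-2-methyl-3,4-dihydro-2H-chromen-2-yl]butanal
Product: 12 4-[(2R)-5-bromo-6,7,8-trimethoxy-2-methyl-3,4-dihydro-2H-chromen-2-yl]-2-methylidenebutanal
Conditions: 37% aq HCHO, pyrrolidine (10 mol%), propionic acid (10 mol%), iPrOH, 45 °C
Reagents that add atoms: formaldehyde, C=O
Why: Amine-catalysed Mannich condensation with formaldehyde and β-elimination (α-methylenation of an aldehyde), which should stop at the 2-alkylacrolein because no α-hydrogen remains.

Step 8
Reactants: 12 4-[(2R)-5-bromo-6,7,8-trimethoxy-2-methyl-3,4-dihydro-2H-chromen-2-yl]-2-methylidenebutanal; 13 (3E)-3-methylpenta-1,3-diene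
Product: 14 (1R,2R)-1-{2-[(2R)-5-bromo-6,7,8-trimethoxy-2-methyl-3,4-dihydro-2H-chromen-2-yl]ethyl}-2,3-dimethylcyclohex-3-ene-1-carbaldehyde
Conditions: 13 (5 equiv), B-(o-tolyl)oxazaborolidine from (S)-α,α-diphenylprolinol (20 mol%) activated with Tf2NH (20 mol%), CH2Cl2, −78 °C
Reagents that add atoms: none
Why: The cationic boron Lewis acid binds the formyl oxygen of the s-trans 2-alkylacrolein and the diene adds in a concerted, asynchronous [4+2] cycloaddition; the closest known reaction type is the oxazaborolidinium-catalysed enantioselective Diels–Alder reaction of 2-substituted acroleins with acyclic dienes. The cyclohexene ring is closed by intermolecular cycloaddition, suprafacial on both partners, which forms C5–C6 and C1–C2 together and leaves the double bond at C3=C4. Regioselectivity is needed and should come from the leading bond between the enal β-carbon and the unsubstituted diene terminus, the less hindered end and the one favoured by the terminal methyl donor, so that the quaternary α-carbon joins the methyl-bearing terminus. The configuration at C2 relative to C1 is fixed by the (E)-geometry of the diene together with the endo position of the small formyl group (the long alkyl chain lies exo), which places CHO cis to the C2 methyl as the Alder endo rule predicts. The absolute configuration at C1 is controlled by the catalyst, whose aryl group shields one face of the bound enal; the (S)-prolinol-derived catalyst is expected to give the (1R,2R) adduct, and the mirror-image catalyst is available should the sense prove opposite. The remote chromane stereocenter is a spectator, and the aryl bromide and ether groups are not expected to interfere.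

Step 9
Reactants: 14 (1R,2R)-1-{2-[(2R)-5-bromo-6,7,8-trimethoxy-2-methyl-3,4-dihydro-2H-chromen-2-yl]ethyl}-2,3-dimethylcyclohex-3-ene-1-carbaldehyde
Product: 16 (2R)-5-bromo-6,7,8-trimethoxy-2-methyl-2-{2-[(1S,2S)-1,2,3-trimethylcyclohex-3-en-1-yl]ethyl}-3,4-dihydro-2H-chromene, via hydrazone 15 (not isolated)
Conditions: N2H4·H2O, diethylene glycol, 130 °C; then KOH, 200 °C, argon
Reagents that add atoms: none
Why: Wolff–Kishner reduction of a non-enolisable aldehyde on a quaternary carbon to the methyl group, with no stereocenter at risk and air excluded so that no diimide can form.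

Step 10
Reactants: 16 (2R)-5-bromo-6,7,8-trimethoxy-2-methyl-2-{2-[(1S,2S)-1,2,3-trimethylcyclohex-3-en-1-yl]ethyl}-3,4-dihydro-2H-chromene
Product: 17 (2R)-5-bromo-6,7,8-trimethoxy-2-methyl-2-{2-[(1S,2S)-1,2,3-trimethylcyclohex-3-en-1-yl]ethyl}-2H-chromene
Conditions: DDQ (1.5 equiv), 1,4-dioxane, 90 °C
Reagents that add atoms: none
Why: DDQ dehydrogenation of a chromane to a 2H-chromene by hydride abstraction from benzylic C4 (a cation stabilised by the ring oxygen and the para methoxy group) and loss of H3; C2 is quaternary, so the double bond can only arise at C3=C4.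

Step 11
Reactants: 17 (2R)-5-bromo-6,7,8-trimethoxy-2-methyl-2-{2-[(1S,2S)-1,2,3-trimethylcyclohex-3-en-1-yl]ethyl}-2H-chromene
Product: 20 (2R)-6,7,8-trimethoxy-2-methyl-2-{2-[(1S,2S)-1,2,3-trimethylcyclohex-3-en-1-yl]ethyl}-2H-chromen-5-ol (target), via aryllithium 18 (not isolated), via arylboronate 19 (not isolated)
Conditions: n-BuLi (1.1 equiv), THF, −78 °C; B(OMe)3, −78 to 0 °C; then 30% H2O2, aq NaOH, 0 °C
Reagents that add atoms: hydrogen peroxide, OO
Why: Bromine–lithium exchange, borylation and oxidative 1,2-aryl shift of the boronate (ipso-hydroxylation) should convert the aryl bromide into the phenol at low temperature without touching either alkene or the stereocenters.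

**Compound list**

1 | 1,2,3-trimethoxybenzene | COc1cccc(OC)c1OC | starting material
2 | 1,5-dibromo-2,3,4-trimethoxybenzene | COc1c(Br)cc(Br)c(OC)c1OC | intermediate
3 | (2,6-dibromo-3,4,5-trimethoxyphenyl)lithium | [Li]c1c(Br)c(OC)c(OC)c(OC)c1Br | intermediate (not isolated)
4 | 1,3-dibromo-2-iodo-4,5,6-trimethoxybenzene | Brc1c(I)c(Br)c(OC)c(OC)c1OC | intermediate
5 | (R)-(−)-linalool, (3R)-3,7-dimethylocta-1,6-dien-3-ol | CC(C)=CCC[C@@](C)(O)C=C | starting material
6 | 9-[(3S)-3-hydroxy-3,7-dimethyloct-6-en-1-yl]-9-borabicyclo[3.3.1]nonane | CC(C)=CCC[C@@](C)(O)CCB1C2CCCC1CCC2 | intermediate (not isolated)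
7 | (3R)-1-(2,6-dibromo-3,4,5-trimethoxyphenyl)-3,7-dimethyloct-6-en-3-ol | CC(C)=CCC[C@@](C)(O)CCc1c(Br)c(OC)c(OC)c(OC)c1Br | intermediate
8 | (2R)-5-bromo-6,7,8-trimethoxy-2-methyl-2-(4-methylpent-3-en-1-yl)-3,4-dihydro-2H-chromene | CC(C)=CCC[C@]1(C)CCc2c(Br)c(OC)c(OC)c(OC)c2O1 | intermediate
9 | 3-[(2S)-5-bromo-6,7,8-trimethoxy-2-methyl-3,4-dihydro-2H-chromen-2-yl]propanal | O=CCC[C@]1(C)CCc2c(Br)c(OC)c(OC)c(OC)c2O1 | intermediate
10 | (2R)-5-bromo-6,7,8-trimethoxy-2-(4-methoxybut-3-en-1-yl)-2-methyl-3,4-dihydro-2H-chromene (E/Z mixture) | COC=CCC[C@]1(C)CCc2c(Br)c(OC)c(OC)c(OC)c2O1 | intermediate (not isolated)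
11 | 4-[(2R)-5-bromo-6,7,8-trimethoxy-2-methyl-3,4-dihydro-2H-chromen-2-yl]butanal | O=CCCC[C@]1(C)CCc2c(Br)c(OC)c(OC)c(OC)c2O1 | intermediate
12 | 4-[(2R)-5-bromo-6,7,8-trimethoxy-2-methyl-3,4-dihydro-2H-chromen-2-yl]-2-methylidenebutanal | C=C(C=O)CC[C@]1(C)CCc2c(Br)c(OC)c(OC)c(OC)c2O1 | intermediate
13 | (3E)-3-methylpenta-1,3-diene | C=C/C(C)=C/C | starting material
14 | (1R,2R)-1-{2-[(2R)-5-bromo-6,7,8-trimethoxy-2-methyl-3,4-dihydro-2H-chromen-2-yl]ethyl}-2,3-dimethylcyclohex-3-ene-1-carbaldehyde | O=C[C@@]1(CC[C@]2(C)CCc3c(Br)c(OC)c(OC)c(OC)c3O2)CCC=C(C)[C@H]1C | intermediate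
15 | hydrazone of 14, [(1R,2R)-1-{2-[(2R)-5-bromo-6,7,8-trimethoxy-2-methyl-3,4-dihydro-2H-chromen-2-yl]ethyl}-2,3-dimethylcyclohex-3-en-1-yl]methylidenehydrazine | NN=C[C@@]1(CC[C@]2(C)CCc3c(Br)c(OC)c(OC)c(OC)c3O2)CCC=C(C)[C@H]1C | intermediate (not isolated)
16 | (2R)-5-bromo-6,7,8-trimethoxy-2-methyl-2-{2-[(1S,2S)-1,2,3-trimethylcyclohex-3-en-1-yl]ethyl}-3,4-dihydro-2H-chromene | C[C@@]1(CC[C@]2(C)CCc3c(Br)c(OC)c(OC)c(OC)c3O2)CCC=C(C)[C@H]1C | intermediate
17 | (2R)-5-bromo-6,7,8-trimethoxy-2-methyl-2-{2-[(1S,2S)-1,2,3-trimethylcyclohex-3-en-1-yl]ethyl}-2H-chromene | C[C@@]1(CC[C@]2(C)C=Cc3c(Br)c(OC)c(OC)c(OC)c3O2)CCC=C(C)[C@H]1C | intermediate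
18 | [(2R)-6,7,8-trimethoxy-2-methyl-2-{2-[(1S,2S)-1,2,3-trimethylcyclohex-3-en-1-yl]ethyl}-2H-chromen-5-yl]lithium | C[C@@]1(CC[C@]2(C)C=Cc3c([Li])c(OC)c(OC)c(OC)c3O2)CCC=C(C)[C@H]1C | intermediate (not isolated)
19 | dimethyl [(2R)-6,7,8-trimethoxy-2-methyl-2-{2-[(1S,2S)-1,2,3-trimethylcyclohex-3-en-1-yl]ethyl}-2H-chromen-5-yl]boronate | C[C@@]1(CC[C@]2(C)C=Cc3c(B(OC)OC)c(OC)c(OC)c(OC)c3O2)CCC=C(C)[C@H]1C | intermediate (not isolated)
20 | (2R)-6,7,8-trimethoxy-2-methyl-2-{2-[(1S,2S)-1,2,3-trimethylcyclohex-3-en-1-yl]ethyl}-2H-chromen-5-ol | COc1c(O)c2c(c(OC)c1OC)O[C@](C)(CC[C@]1(C)CCC=C(C)[C@H]1C)C=C2 | target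

**Step count and risks**

Total step count: 11. Longest linear sequence: 11 steps (from 1 to 20); 9 steps from (R)-linalool 5.

Steps most likely to fail:

1. Step 8 (Diels–Alder). What may go wrong: insufficient facial discrimination by the catalyst on a dienophile with several Lewis-basic ether oxygens, erosion of endo selectivity, or partial bonding of the substituted diene terminus to the β-carbon, each of which would give isomers that are hard to separate. Fallback, changing from catalyst control to auxiliary control in a cationic Diels–Alder reaction: the fallback sets out from enal 12, which is condensed with one enantiomer of anti-pentane-2,4-diol (PPTS, benzene, reflux with water removal) to give the chiral 2-alkenyl-4,6-dimethyl-1,3-dioxane F1. TMSOTf (CH2Cl2, −78 °C) should open the acetal to an alkoxy-substituted allyl cation, which adds to diene 13 stepwise with the same "ortho" and endo preferences while the diol controls the face, and recloses to the cycloadduct acetal F2. Hydrolysis (1 M aq HCl, THF, rt) then returns to the route at aldehyde 14. The diol enantiomer that furnishes 14 is the one used.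

2. Step 10 (DDQ dehydrogenation). What may go wrong: competing hydride abstraction at the allylic positions of the cyclohexene, or over-oxidation of the electron-rich arene at the temperature needed. Fallback, reversing the last two operations so that the dehydrogenation runs at room temperature through an ortho-quinone methide: the fallback sets out from chromane 16, whose Pd-catalysed hydroxylation (Pd2(dba)3, tBuXPhos, KOH, dioxane/H2O, 100 °C) should give the 5-hydroxychromane F3. Oxidation of this ortho-alkylphenol with Ag2O (benzene, rt) should give the ortho-quinone methide F4 (not isolated), whose 1,5-hydrogen shift from C3 to oxygen delivers the chromenol and comes back to the route at target 20.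

3. Step 3 (B-alkyl Suzuki coupling). What may go wrong: slow transmetalation at an arylpalladium flanked by two bromines, β-hydride elimination of the alkyl group, or competing insertion into a C–Br bond. Fallback, changing the C–C bond formation to a Heck reaction followed by selective alkene reduction: the fallback sets out from 5 and 4, which under ligand-free phase-transfer Heck conditions (Pd(OAc)2, Bu4NCl, NaHCO3, DMF, 70 °C) should give the (E)-styrenyl carbinol F5. Diimide, generated from 2-nitrobenzenesulfonylhydrazide and Et3N (CH2Cl2, rt), should then reduce the disubstituted double bond in preference to the trisubstituted one and return to the route at alcohol 7.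

**Further compounds**

F1 | step 8 | 2-{4-[(2R)-5-bromo-6,7,8-trimethoxy-2-methyl-3,4-dihydro-2H-chromen-2-yl]but-1-en-2-yl}-trans-4,6-dimethyl-1,3-dioxane (hand of the diol unit not drawn here or in F2) | C=C(CC[C@]1(C)CCc2c(Br)c(OC)c(OC)c(OC)c2O1)C1OC(C)CC(C)O1
F2 | step 8 | 2-[(1R,2R)-1-{2-[(2R)-5-bromo-6,7,8-trimethoxy-2-methyl-3,4-dihydro-2H-chromen-2-yl]ethyl}-2,3-dimethylcyclohex-3-en-1-yl]-trans-4,6-dimethyl-1,3-dioxane | CC1CC(C)OC(O1)[C@@]4(CC[C@]2(C)CCc3c(Br)c(OC)c(OC)c(OC)c3O2)CCC=C(C)[C@H]4C
F3 | step 10 | (2R)-6,7,8-trimethoxy-2-methyl-2-{2-[(1S,2S)-1,2,3-trimethylcyclohex-3-en-1-yl]ethyl}-3,4-dihydro-2H-chromen-5-ol | C[C@@]1(CC[C@]2(C)CCc3c(O)c(OC)c(OC)c(OC)c3O2)CCC=C(C)[C@H]1C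
F4 | step 10 | (2R)-6,7,8-trimethoxy-2-methyl-2-{2-[(1S,2S)-1,2,3-trimethylcyclohex-3-en-1-yl]ethyl}-2,3-dihydro-5H-chromen-5-one (ortho-quinone methide) | COC1=C(OC)C(=O)C2=CC[C@@](C)(CC[C@]3(C)CCC=C(C)[C@H]3C)OC2=C1OC
F5 | step 3 | (1E,3R)-1-(2,6-dibromo-3,4,5-trimethoxyphenyl)-3,7-dimethylocta-1,6-dien-3-ol | CC(C)=CCC[C@@](C)(O)/C=C/c1c(Br)c(OC)c(OC)c(OC)c1Br
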